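Readings and results are simulated from invented constants, noise included.

The amounts charged set the question: how fast intermediate D is made, and how fast that making slows.

| flask | starting material | partner | remark | time |
|---|---|---|---|---|
| ochre | 17 mM | 1.2 equiv | run made earlier |  |
| teal | 17 mM | 1.9 equiv | run made earlier |  |
| grey | 8.5 mM | 2.5 equiv | run made earlier |  |
| flask | 17 mM | 2.50 equiv |  | 6.0 min |

| run | time / min | intermediate D / % | target / % |
|---|---|---|---|
| ochre | 0.200 | 1.1 | 8.5 |
| ochre | 0.500 | 5.0 | 14.8 |
| ochre | 1.00 | 4.4 | 18.1 |
| ochre | 2.50 | 1.5 | 17.8 |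
| ochre | 6.00 | 0.4 | 19.0 |
| teal | 0.200 | 2.2 | 9.1 |
| teal | 0.500 | 6.2 | 14.8 |
| teal | 1.00 | 7.1 | 17.2 |
| teal | 2.50 | 2.6 | 18.2 |
| teal | 6.00 | 0 | 17.5 |
| grey | 0.200 | 0.9 | 8.8 |
| grey | 0.500 | 4.9 | 13.9 |
| grey | 1.00 | 4.0 | 17.3 |
| grey | 2.50 | 0.4 | 17.9 |
| grey | 6.00 | 0.4 | 17.7 |

(standard deviation of a reading: 0.5 percentage points)

1. when, up to 6.0 min, the flask holds most intermediate D
2. the amount of intermediate D, in percent of the starting material charged, at that time



Grey is charged with half the starting material of ochre, yet at a charged c(partner) of 21.2 mM against 20.4 mM its highest D reading, 4.9%, stands beside ochre's 5.0%. So c(partner) is the concentration to follow.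

Two rates slow the gain. The rise of target in ochre reads as a source, the starting material, fading at 2.97 min⁻¹, and the D readings fall at 0.717 min⁻¹ in ochre and 0.670 min⁻¹ in teal, although teal is charged with 32.3 mM of partner. With the fall so alike, a peak is taken here to follow the making rate, which gives the peak order, the power of charged c(partner) that carries one highest D reading to another (an apparent reaction order): 0.763, read from teal and ochre.

The flask, charged at 42.5 mM, should make D 1.75 times as fast as ochre, giving an estimated peak of 8.75%. The two rates place it near 0.631 min, a little later for the lag in the first readings, with the source down to a factor 0.153. Hardly any of that peak should remain at 6.0 min.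

The forecast, holding that “D seems to follow absolute partner concentration”, gave 9.5% at 0.75 min, more than this reckoning's peak.

The flask holds most intermediate D, 10.5%, at 0.814 min, which is 1.7 percentage points above the reckoning, and it holds 0.0416% at 6.00 min.

    starting material → intermediate A (k = 0.0450 s⁻¹)
    starting material → target (k = 0.00990 s⁻¹)
    partner + intermediate A ⇌ intermediate B (K = 19.0 M⁻¹, k = 1.40 M⁻¹ s⁻¹)
    intermediate A ⇌ intermediate C (K = 2.10, k = 0.100 s⁻¹)
    partner + intermediate B ⇌ intermediate D (K = 330 M⁻¹, k = 8.30 M⁻¹ s⁻¹)
    partner + intermediate B → side product (k = 2.80 M⁻¹ s⁻¹)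
    partner → decomposed reagent (k = 0.0220 s⁻¹)

The neighbouring flask with 10.0 equiv of partner is charged at c(partner) 170 mM, 4.00 times the charge of the flask. Carried from the flask's result, the peak order gives it 30.3%. That neighbouring flask reaches a peak of 31.6% of intermediate D, which is 1.3 points above.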